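Readings and results come from a simulation on assumed constants.

The trap in these runs is to compare them at equal times, when each holds different amounts of starting material and target at once.

| setting | larch | cedar | maple | ash |
|---|---|---|---|---|
| starting material | 0.150 M | 0.0600 M | 0.150 M | 0.0370 M |
| free catalyst | 0.00750 M | 0.00750 M | 0.00370 M | 0.00750 M |
| time |  |  |  | 23 min |

- larch run (time / min: [target] / M): 0.83: 0.0042; 2.5: 0.0160; 4.8: 0.0315; 7.6: 0.0511; 11: 0.0766; 15: 0.1005; 19: 0.1184; 23: 0.1314
- cedar run (time / min: [target] / M): 0.83: 0.0021; 2.5: 0.0058; 4.8: 0.0106; 7.6: 0.0169; 11: 0.0243; 15: 0.0317; 19: 0.0384; 23: 0.0435
- maple run (time / min: [target] / M): 0.83: 0.0023; 2.5: 0.0070; 4.8: 0.0130; 7.6: 0.0230; 11: 0.0384; 15: 0.0589; 19: 0.0787; 23: 0.0977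

(readings scatter by 4 × 10⁻⁴ M)

- Overall: starting material -> target, with free catalyst as catalyst.
- Constant volume, constant temperature.
- An order is taken over about fifteen percent of the charge, up and down.

- apparent order in [starting material] of the starting rate, round the charge of the larch run (the rate where two percent of its starting material have turned into target) (one fixed amount of target, the same in the runs compared)
- apparent order in [free catalyst] of the starting rate, round the charge of the larch run (the rate where two percent of its starting material have turned into target)
- the cedar run starts with 0.0900 M less of starting material than the larch run, and with no target. Compared where both hold the same amount of starting material, once fifteen percent of what the cedar run was charged with has turned into target, is the cedar run faster, slower or alike (within a tenth)?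
- target in the ash run at 23 min, as a share of the starting material charged

What do you compare instead? The fall of ln S per minute, called λ, where S is the starting material left: the charge Q less the target P. This is a pseudo-first-order rate constant, rate divided by S, and a rate simply proportional to S gives one λ at one catalyst charge.

Do larch and cedar share one λ? No. They have the same catalyst charge, and their S ranges overlap. Cedar from 2.5 min to 7.6 min gives 0.0449 min⁻¹ at a mean target of 0.0113 M. Larch from 11 min to 19 min gives 0.105 min⁻¹ at 0.0975 M, so the λ read in that larch stretch is larger than the one read in the cedar stretch.

Isn't that merely the larger charge? λ has S divided out and the two stretches cover like S, so I take the target held as the difference. I therefore draw λ = a + bP through the two readings. The slope b is 0.701 M⁻¹ min⁻¹ and the intercept a is 0.0370 min⁻¹.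

What do you carry forward? The crossover target, P× = a/b, the amount of target at which, at the catalyst charge of larch and cedar, target and catalyst contribute equally to λ. Here it reads 0.0527 M.

What does it say of the ash run? Its charge of 0.0370 M is smaller than P×. Integrating the rate (a + bP)(Q − P) gives the converted share f = (E − 1)/(E + Q/P×), with E = exp[(a + bQ)t]. For the ash run at 23 min, E is 4.25, so I commit to 65.6%. At equal target, λ is equal at one catalyst charge, so I also expect an order of 1 in starting material.

The forecast gives an order of 1.05 in starting material (0.92 to 1.18) and 1.1 in free catalyst (0.95 to 1.25). It calls cedar slower and puts the ash run at 68% (64% to 72%), which is above my figure. Its ground: “So target accelerates the reaction, which maple's upward curve also shows.”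

The flask gives orders of 1.0 and 1.1, cedar slower, and 66.7% in the ash run.

    free catalyst + starting material → target + free catalyst (6.060 M⁻¹ min⁻¹)
    free catalyst + impurity → spent catalyst
    starting material + target → 2 target (0.7140 M⁻¹ min⁻¹)

The ash run's target at 23 min, 0.0247 M, stands under P×, and P/(P + P×) gives target 31.9% of that run's λ at that time. The impurity takes 0.00123 M of free catalyst at the start, but the ash run has the catalyst charge of larch and cedar, so their readings of a already hold that loss. For cedar against larch at equal starting material, P× gives 0.407, drawn from the same two runs as the simulated ratio of 0.41, so this is a use of P× and no test of it. Without the path from starting material and target to more target, that ratio is 1.0.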